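One turnover, one Z made per L charged, is the unit to count in here: the count N = cZ/cL at a stated time is the turnover number of a flask.

| flask | D | E | G | L | remark | time |
|---|---|---|---|---|---|---|
| dusk | 0.24 M | 0.12 M | 32 mM (held) | 0.48 mM | run made earlier |  |
| winter | 0.24 M | 0.48 M | 32 mM (held) | 0.48 mM | run made earlier |  |
| spring | 0.24 M | 0.24 M | 32 mM (held) | 0.96 mM | run made earlier |  |
| flask | 0.24 M | 0.240 M | 32 mM (held) | 0.48 mM |  | 8.0 h |

- dusk (time / h: Z / %): 0.417: 0.9; 0.667: 2.1; 1.00: 3.4; 2.00: 6.4; 3.00: 8.9; 5.00: 13.0
- winter (time / h: Z / %): 0.833: 1.6; 1.50: 1.4; 2.50: 4.6; 3.00: 5.6; 4.00: 7.0; 5.00: 9.0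
- spring (time / h: Z / %): 0.417: 1.1; 0.667: 1.7; 1.33: 4.9; 2.50: 8.0; 5.00: 14.9

(readings scatter by 0.5 percentage points)

- what was read earlier has a scatter of 0.5 percentage points, one standard deviation
- at the start none of G is in solution
- Q is what G becomes in solution

* amount of Z at 8.0 h, in percent of the D charged
* concentration of Q in solution at 8.0 h, in percent of saturation

The bench rule treats a catalyst as a multiplier of rate, so that, with the time and the other charges held, N stays the same whatever cL is. The E of the flask, 0.240 M, lies midway on a logarithmic scale between the dusk and winter charges, so the mean of their readings at 5.00 h, 11.0 %, stands in for the flask at that time, with N = 55.0. Applied honestly, the rule puts spring, with twice the L at the same E, at 22.0 %. Spring reads 14.9 %, with N = 37.2, so the rule has already stopped working between these two charges of L. The turnover slope, the fall of ln N per unit rise of ln cL with the time and the other charges held, read here as 0.562, measures that border: zero is the bench rule, and one means Z does not respond to cL.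

The growth of N also slows with time. The turnover frequency of dusk reads 17.0 h⁻¹ over its first hour and 10.2 h⁻¹ over its last stretch, a first-order decline read as 0.145 h⁻¹. Scaled to the flask, that decline adds 18.1 turnovers up to 8.0 h, so this reckoning commits to N = 73.1, or 14.6 % Z.

The forecast, “allowing for D depletion, mild decay and the lag”, stands at 16.5 % Z and 97 % of saturation. The flask gives 13.8 % Z and Q at 86.9 % of saturation, so Z lies 0.80 percentage points below this reckoning.

    D + Q + L → L + Z (k = 9050 M⁻² h⁻¹)
    E + Q + L → L + J (k = 19700 M⁻² h⁻¹)
    G ⇌ Q, rate k3*(csat - [Q]) (kL = 1.18 h⁻¹)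
    L → X (k = 0.372 h⁻¹)

The result is a count of 68.9 in the flask. The slope carries that count to the neighbouring flask, charged with 0.190 mM of L and otherwise the same: N = 116, which means 9.19 % Z. The neighbouring flask gives 7.55 % Z, a count of 95.3, lower than reckoned and higher than the 68.9 of the first flask.

Readings and results stem from a simulated flask on assumed constants; noise was put on by code.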